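## The problem

The target 47 is a pentacyclic lactam. Its atoms are labelled along the skeleton as C1 (the CH that carries CO2Me), C2, C3 (quaternary), C4 (lactam carbonyl), N5, C6, C7, C8, C9, C10=C11, C12 (ring-fusion CH), C13, C14, C15 (quaternary, CH2OAc), C16, C17, C18 (carbinol), C19 (CH–CH3) and C20, and these labels are kept for every intermediate. Ring A (C1, C2, C3, C11, C12) and the cyclopentene ring B (C10–C14) share C11–C12; ring C (C3, C11, C10, C9, C8, C7, C15) and the δ-lactam ring D (C3, C4, N5, C6, C7, C15) form a bicyclo[4.3.1]decane with C15 as one-carbon bridge; the azonane ring E (N5, C6, C7, C15–C20) ties N5 back to C15. There are seven stereocentres, (1R,3R,7S,12R,15R,18R,19R), among them the adjacent quaternary carbons C3 and C15. C12 is the only centre a catalyst can set on an achiral chain; C3 can be derived from it through a ring-fusion constraint and C1 through the convex face of the A/B bicycle, C7 is dictated by the bridged bicycle, C15 by the more open face of that bicycle, and the remote pair C18/C19 needs a reagent. Fragile points are the C1 ester (on the concave face beside C13 and C15, probably the less stable epimer), the primary acetate, and any C1 ketone, which is β,γ-unsaturated with a C12–H that is both allylic and α to the carbonyl. The tetrasubstituted C10=C11 alkene is inert to boranes and mild reductants and serves as a fixed point. The feature that invites the key step is ring B: a cyclopentene whose alkene carbon C11 is shared with rings A and C and whose allylic C12–H is the ring fusion is what a 1-vinylbicyclo[3.1.0]hexane (cyclopropane C11–C12–C13, vinyl group C10=C14 on C11) leaves after a vinylcyclopropane-to-cyclopentene shift.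

## Retrosynthesis

**C1 ester (47 ⇐ 46 ⇐ 45 ⇐ 44).** No skeletal bond is cut. The C1 ester is epimerisable and on the hindered face, so it is carried as a silyl-protected CH2OH and revealed last. This asks for a primary-selective oxidation beside the free C18 alcohol and a neutral esterification.

**Ring E (44 ⇐ 43).** The N5–C20 bond is cut, giving a lactam N–H and a primary iodide. Cuts at C17–C18 or C16–C17 would set C18 during ring closure or need a vinyl group on the neopentyl C15; the N–C cut lets C18 and C19 be fixed on an open chain. The precursor is a rigid tetracycle whose chain is held on the lactam face of C15. The forward step must close a nine-membered ring by N-alkylation.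

**Side chain (43 ⇐ 42 ⇐ 41 ⇐ 40 ⇐ 38 + 39; 38 ⇐ 37 ⇐ 35).** The C18–C19 bond is cut as an auxiliary-controlled syn-aldol between aldehyde 38 and imide 39. This sets both remote centres by reagent control, independent of the core, and the imide carbonyl becomes C20. Aldehyde 38 comes from the allyl group of 35.

**C15 (35 ⇐ 34 ⇐ 32 ⇐ 31 ⇐ 30).** The C15–C16 bond is cut as allylation of a nitrile-stabilised carbanion; the nitrile (later CH2OAc) comes from the C15 ketone of 30. The C3–C15 bond is never formed: it is a bond of 4, and C15 is completed from a carbonyl carbon by reactions that tolerate congestion. The forward step needs the allyl halide to enter on the lactam face.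

**Ring D (30 ⇐ 28 ⇐ 27).** N5–C4 and N5–C6 are cut together: an unsubstituted nitrogen nucleophile adds to the α-methylene ketone 28 and the amine lactamises onto the C3 methyl ester. C6 is a one-carbon aldehyde unit brought in by olefination of β-keto phosphonate 27. C7 needs no control because only one epimer can close the bicycle.

**Ring C (27 ⇐ 25).** The C7–C15 bond is cut as intramolecular acylation of a phosphonate carbanion by the activated C15 carboxyl of half-ester 25. The phosphonate is used twice (acylation, then olefination), which is why the side chain carries it from the first step. The step needs the two C3 carboxyls to be distinguishable.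

**The two C3 carboxyls (25 ⇐ 24 ⇐ 23 ⇐ 21).** They are told apart by iodolactonisation of the diacid from 21. The new C11–I bond must be cis to C12–H (cis-fused bicyclo[3.3.0]octane), so only the carboxyl on the other face can close onto C10; zinc then returns the alkene. A lactone tether from C1 was rejected because a bridge across ring A fights the torsion the C11=C10 fusion imposes.

**C1 (21 ⇐ 20 ⇐ 18 ⇐ 17).** The exocyclic C1 carbon is introduced by non-basic methylenation of ketone 17 and hydroborated from the convex face. An enol triflate/carbonylation at C1 was rejected because enolisation of 17 towards C12 would compete and destroy C12.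

**Ring B, the key step (17 ⇐ 16 ⇐ 15 ⇐ 14).** The C13–C14 bond is cut and C11–C13 restored, leading back to vinylcyclopropane 14. The rearrangement is run on ketal 15 under nickel catalysis, so that the ring-fusion bond C11–C12 is neither acyl-activated nor homolysed.

**Cyclopropane (14 ⇐ 13 ⇐ 11 ⇐ 9).** C12–C11 and C12–C13 are cut as an enantioselective intramolecular cyclopropanation of diazoketone 13. This is the only catalytic asymmetric step and the source of all core stereochemistry.

**Diene and chain (9 ⇐ 8 ⇐ 6 + 3; 6 ⇐ 4 + 5; 3 ⇐ 2 ⇐ 1).** The two methylene carbons C13 and C14 come from a C2 alkene in an enyne metathesis of 8. Alkyne 8 comes from α-alkynylation of triester 6 (from 4 and 5) with stannane 3, made from 1 through 2.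

## Roads not taken

**Alternative 1:** The cut is C17–C18 in ring E. CrCl2 with catalytic NiCl2 would couple the (Z)-vinyl iodide on C15 of the seco aldehyde A2 with its α-methyl aldehyde to give the (Z)-allylic alcohol A1, one hydrogenation from the target.
- Merits: this coupling is the best-founded way to medium rings, forms a C–C bond at neutral pH, tolerates ester, lactam and acetate, and leaves a disubstituted alkene that can be hydrogenated beside the tetrasubstituted one.
- Weak points: C18 is set in the ring-closing step with only the C19 methyl (Felkin–Anh) and the ring to guide it; the aldehyde of A2 is α-chiral and β to the lactam nitrogen, so it can epimerise or eliminate; a (Z)-iodovinyl group must be built on the neopentyl C15; and the step says nothing about rings A–D.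
- Comparison: for ring E alone this cut is better than the N-alkylation of 43, and that is conceded. The chosen plan sets against it that C18 and C19 are both fixed by the auxiliary in 40 before ring closure, and that its key step supplies ring B and the absolute configuration of the core.

**Alternative 2:** The cut is C3–C15. The silyl ketene acetal of the eleven-membered allylic lactone A4 would rearrange [3,3] (Ireland–Claisen) to the acid A3, joining the two quaternary carbons and contracting the macrocycle to ring C.
- Merits: one step makes the most congested bond, both quaternary centres and ring C, and leaves a carboxyl and a vinyl group where the lactam and ring E need them.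
- Weak points: the ketene acetal geometry is set by the macrocycle, not by the base; chair and boat transition states give different relative configurations; a fully substituted enolate carbon meeting a trisubstituted alkene carbon is at the steric limit; A4 needs a trisubstituted alkene of defined geometry; and ring A is still open in A3, so C1 and C12 must be set later.
- Comparison: in directness at the vicinal quaternary pair this road is superior: one step against steps 15–24 here. The chosen plan sets against it that the C3–C15 bond is bought with 4, that C3 rests on a ring-fusion rule (step 15) and C15 on simple face shielding (step 22), and that rings A and B with C12 come from one catalytic asymmetric step.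

**Alternative 3:** The cut is C6–C7. Anodic decarboxylation of the N-carboxymethyl nine-membered lactam A6 would give an N-acyliminium ion that the allylsilane on C15 attacks across the ring, closing ring D and giving A5 with a vinyl group on C7.
- Merits: the oxidant is the electrode; C7 is forced by the bicycle; the vinyl group and enol triflate of A5 are poised to close ring C by cross-coupling.
- Weak points: A6 already holds both quaternary carbons and a nine-membered lactam that must be closed at the neopentyl C4 carboxyl; the allylsilane can be oxidised at the anode; the unsubstituted iminium ion is easily captured by solvent; ring C is left to a late coupling at a tetrasubstituted carbon.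
- Comparison: as a ring-D closure it is on a par with step 20 and more elegant, since no C15 carbonyl is needed and C7 arrives functionalised. The chosen plan sets against it cheap reagents and a medium ring closed last on a rigid tetracycle instead of first on a flexible chain.

Key step: step 10

Remark on the chemistry: the sense of induction in step 8 is assumed to be (S,S)-ligand → (1R,5S)-14; if the opposite sense is found, the (R,R)-ligand is used and nothing else changes.

Remark on the chemistry: the spatial arrangement at C12 is the same from 14 to 47; only its CIP descriptor changes (S in 14–17, R from 18 on).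

## Route

Step 1
Reactants: 1 5-iodopent-1-yne
Product: 2 diethyl pent-4-yn-1-ylphosphonate
Conditions: P(OEt)3 (neat), 130 °C
Reagents that add atoms: triethyl phosphite, CCOP(OCC)OCC
Why: Michaelis–Arbuzov reaction of a primary iodide; the terminal alkyne is inert under these neutral thermal conditions.

Step 2
Reactants: 2 diethyl pent-4-yn-1-ylphosphonate
Product: 3 diethyl [5-(trimethylstannyl)pent-4-yn-1-yl]phosphonate
Conditions: Me3SnNMe2, THF, 60 °C
Reagents that add atoms: (dimethylamino)trimethylstannane, CN(C)[Sn](C)(C)C
Why: Aminostannanes stannylate terminal alkynes by amine exchange without added base, so the CH2 next to phosphorus is not deprotonated.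

Step 3
Reactants: 4 dimethyl malonate; 5 tert-butyl bromoacetate
Product: 6 1-tert-butyl 2,2-dimethyl ethane-1,2,2-tricarboxylate
Conditions: NaH, THF, 0 °C → rt (4 in excess)
Reagents that add atoms: none
Why: Malonate C-alkylation with an α-halo ester; the excess of 4 suppresses dialkylation.

Step 4
Reactants: 6 1-tert-butyl 2,2-dimethyl ethane-1,2,2-tricarboxylate; 3 diethyl [5-(trimethylstannyl)pent-4-yn-1-yl]phosphonate
Product: 8 1-tert-butyl 2,2-dimethyl 7-(diethoxyphosphoryl)hept-3-yne-1,2,2-tricarboxylate, via alkynyllead triacetate 7 (not isolated)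
Conditions: 3, Pb(OAc)4, CHCl3, rt; then sodium salt of 6 (NaH, DMSO), rt
Reagents that add atoms: none
Why: Tin–lead exchange gives 7, which transfers its alkynyl group to the soft tertiary carbanion of 6 by ligand coupling at tetravalent lead, a known α-alkynylation of substituted 1,3-dicarbonyl salts that accepts alkyl-substituted alkynes; no alkylidene carbene is involved, so the chain cannot insert.

Step 5
Reactants: 8 1-tert-butyl 2,2-dimethyl 7-(diethoxyphosphoryl)hept-3-yne-1,2,2-tricarboxylate
Product: 9 1-tert-butyl 2,2-dimethyl 7-(diethoxyphosphoryl)-3,4-dimethylideneheptane-1,2,2-tricarboxylate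
Conditions: H2C=CH2 (4 atm), second-generation Grubbs catalyst RuCl2(H2IMes)(PCy3)(=CHPh) (10 mol%), PhMe, 80 °C
Reagents that add atoms: ethylene, C=C
Why: Cross enyne metathesis of an internal alkyne with ethylene turns each alkyne carbon into a C=CH2 unit and gives the 2,3-disubstituted buta-1,3-diene; pressure and heat are meant to offset the quaternary propargylic carbon.

Step 6
Reactants: 9 1-tert-butyl 2,2-dimethyl 7-(diethoxyphosphoryl)-3,4-dimethylideneheptane-1,2,2-tricarboxylate
Product: 11 8-(diethoxyphosphoryl)-3,3-bis(methoxycarbonyl)-4,5-dimethylideneoctanoic acid, via trimethylsilyl ester 10 (not isolated)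
Conditions: Me3SiOTf, 2,6-lutidine, CH2Cl2, 0 °C; then aq. citric acid
Reagents that add atoms: none
Why: Silyl triflate-mediated cleavage of a tert-butyl ester (loss of isobutene) under buffered aprotic conditions, chosen because protic acid could protonate the diene; methyl and phosphonate esters are untouched.

Step 7
Reactants: 11 8-(diethoxyphosphoryl)-3,3-bis(methoxycarbonyl)-4,5-dimethylideneoctanoic acid
Product: 13 dimethyl 2-(3-diazo-2-oxopropyl)-2-[6-(diethoxyphosphoryl)-3-methylidenehex-1-en-2-yl]propanedioate, via mixed anhydride 12 (not isolated)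
Conditions: iBuOCOCl, N-methylmorpholine, THF, −20 °C; then CH2N2, Et2O, 0 °C
Reagents that add atoms: diazomethane, C=[N+]=[N-]
Why: Acylation of diazomethane by a mixed carbonic anhydride (first stage of the Arndt–Eistert sequence); no HCl is formed that could add to the diene.

Step 8
Reactants: 13 dimethyl 2-(3-diazo-2-oxopropyl)-2-[6-(diethoxyphosphoryl)-3-methylidenehex-1-en-2-yl]propanedioate
Product: 14 dimethyl (1R,5S)-1-[5-(diethoxyphosphoryl)pent-1-en-2-yl]-4-oxobicyclo[3.1.0]hexane-2,2-dicarboxylate
Conditions: CuOTf [(CuOTf)2·C6H6, 5 mol%], 2,2'-(propane-2,2-diyl)bis[(4S)-4-tert-butyl-4,5-dihydrooxazole] (6 mol%), CH2Cl2, rt, slow addition of 13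
Reagents that add atoms: none
Why: Copper-carbene intramolecular cyclopropanation of an α-diazoketone; five-ring formation directs the carbene to the proximal alkene, the cyclopropane is necessarily cis-fused, and the chiral bis(oxazoline) selects the alkene face, setting C11 and C12 (only C12 survives the key step).

Step 9
Reactants: 14 dimethyl (1R,5S)-1-[5-(diethoxyphosphoryl)pent-1-en-2-yl]-4-oxobicyclo[3.1.0]hexane-2,2-dicarboxylate
Product: 15 dimethyl (1R,5S)-1-[5-(diethoxyphosphoryl)pent-1-en-2-yl]-4,4-dimethoxybicyclo[3.1.0]hexane-2,2-dicarboxylate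
Conditions: HC(OMe)3, MeOH, camphorsulfonic acid (cat.), rt
Reagents that add atoms: trimethyl orthoformate, COC(OC)OC
Why: Acid-catalysed ketalisation with the orthoformate as water scavenger; the geminal diester next to C11 disfavours cationic opening of the cyclopropane, and the ketal removes the acyl activation of the C11–C12 bond before the metal step.

Step 10
Reactants: 15 dimethyl (1R,5S)-1-[5-(diethoxyphosphoryl)pent-1-en-2-yl]-4,4-dimethoxybicyclo[3.1.0]hexane-2,2-dicarboxylate
Product: 16 dimethyl (3aS)-6-[3-(diethoxyphosphoryl)propyl]-3,3-dimethoxy-3,3a,4,5-tetrahydropentalene-1,1(2H)-dicarboxylate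
Conditions: Ni(cod)2 (10 mol%), 1,3-bis(2,6-diisopropylphenyl)imidazol-2-ylidene (IPr, 20 mol%), PhMe, 60 °C
Reagents that add atoms: none
Why: Zerovalent nickel bound to the 1,1-disubstituted alkene inserts into the adjacent outer cyclopropane bond C11–C13 to give an η3-allyl/σ-alkyl nickelacycle, and C–C reductive elimination at the far allyl terminus joins C13 to C14 and frees the catalyst. The closest known reaction type is the Ni(cod)2/N-heterocyclic carbene isomerisation of unactivated vinylcyclopropanes to cyclopentenes; the thermal 1,3-shift of 1-vinylbicyclo[3.1.0]hexanones used in triquinane synthesis shows the same change of connectivity. Ring B closes as a five-membered ring by reductive elimination from the six-membered nickelacycle, formally a 1,3-shift of C13 from C11 to C14, which leaves the alkene tetrasubstituted at C10=C11. No stereocentre is formed; C12 takes no part in bond breaking or making and should be retained. The selectivity needed is insertion into C11–C13 and not into the ring-fusion bond C11–C12: the outer bond ends in an unhindered CH2, the inner one is flanked by the ketal carbon, and a nickelacycle from the inner bond could only eliminate to an anti-Bredt alkene and must revert. The ketal makes this safe, since a free C1 ketone would turn C11–C12 into an acyl-activated vinylcyclopropane bond that low-valent nickel opens readily. A temperature of 60 °C also rules out homolysis of C11–C12, whose cyclohexane-1,3-diyl could reclose on either face and racemise 15.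

Step 11
Reactants: 16 dimethyl (3aS)-6-[3-(diethoxyphosphoryl)propyl]-3,3-dimethoxy-3,3a,4,5-tetrahydropentalene-1,1(2H)-dicarboxylate
Product: 17 dimethyl (3aS)-6-[3-(diethoxyphosphoryl)propyl]-3-oxo-3,3a,4,5-tetrahydropentalene-1,1(2H)-dicarboxylate
Conditions: oxalic acid, wet SiO2, CH2Cl2, rt
Reagents that add atoms: water, O
Why: Mild hydrolysis of a dimethyl ketal; weak acid and short contact are chosen so that the β,γ-unsaturated ketone is neither conjugated nor epimerised at C12, and 17 is used at once.

Step 12
Reactants: 17 dimethyl (3aS)-6-[3-(diethoxyphosphoryl)propyl]-3-oxo-3,3a,4,5-tetrahydropentalene-1,1(2H)-dicarboxylate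
Product: 18 dimethyl (3aR)-6-[3-(diethoxyphosphoryl)propyl]-3-methylidene-3,3a,4,5-tetrahydropentalene-1,1(2H)-dicarboxylate
Conditions: Zn, CH2Br2, TiCl4, THF–CH2Cl2, 0 °C → rt
Reagents that add atoms: dibromomethane, BrCBr
Why: Takai–Lombardo methylenation, a non-basic carbonyl olefination suited to easily enolised ketones and tolerant of esters; it removes the carbonyl that makes C12–H labile and brings in the carbon of the C1 ester.

Step 13
Reactants: 18 dimethyl (3aR)-6-[3-(diethoxyphosphoryl)propyl]-3-methylidene-3,3a,4,5-tetrahydropentalene-1,1(2H)-dicarboxylate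
Product: 20 dimethyl (3R,3aR)-6-[3-(diethoxyphosphoryl)propyl]-3-(hydroxymethyl)-3,3a,4,5-tetrahydropentalene-1,1(2H)-dicarboxylate, via alkylborane 19 (not isolated)
Conditions: 9-BBN, THF, 0 °C → rt; then H2O2, pH 7 buffer (NaH2PO4/Na2HPO4)
Reagents that add atoms: hydrogen peroxide, OO
Why: Anti-Markovnikov hydroboration–oxidation of the 1,1-disubstituted alkene only (the tetrasubstituted C10=C11 is inert to 9-BBN); the bulky borane should approach the convex face, that of C12–H, which sets C1 with its CH2OH on the face of C13, and any C1 epimer is separated here. Lactonisation onto the cis ester is disfavoured by the torsion of the ring fusion, so 20 should be isolable.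

Step 14
Reactants: 20 dimethyl (3R,3aR)-6-[3-(diethoxyphosphoryl)propyl]-3-(hydroxymethyl)-3,3a,4,5-tetrahydropentalene-1,1(2H)-dicarboxylate
Product: 21 dimethyl (3R,3aR)-6-[3-(diethoxyphosphoryl)propyl]-3-{[tri(propan-2-yl)silyl]oxymethyl}-3,3a,4,5-tetrahydropentalene-1,1(2H)-dicarboxylate
Conditions: iPr3SiCl, imidazole, DMF, rt
Reagents that add atoms: chlorotri(propan-2-yl)silane, CC(C)[Si](Cl)(C(C)C)C(C)C
Why: Silylation of a primary alcohol; the triisopropylsilyl ether tolerates the bases, hydrides and mild acids that follow and adds bulk on the lower face near C15.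

Step 15
Reactants: 21 dimethyl (3R,3aR)-6-[3-(diethoxyphosphoryl)propyl]-3-{[tri(propan-2-yl)silyl]oxymethyl}-3,3a,4,5-tetrahydropentalene-1,1(2H)-dicarboxylate
Product: 23 iodolactone acid (γ-lactone from the C3 carboxyl trans to H-12 onto C10; iodine on C11 cis to H-12; free C3 carboxyl), via diacid 22 (not isolated)
Conditions: LiOH, THF–MeOH–H2O, 50 °C; aq. citric acid; then I2, NaHCO3, MeCN, rt, 24 h (equilibrating)
Reagents that add atoms: lithium hydroxide, [Li+].[OH-]; iodine, II
Why: Saponification of both hindered esters, then iodolactonisation under thermodynamic control: the iodonium ion of C10=C11 is opened at C10 by a C3 carboxyl to give the five-membered lactone. Because the new C11–I bond must be cis to C12–H for a cis-fused bicyclo[3.3.0]octane, only the carboxyl on the opposite face (the future C15) can close, which sets C3 from C12.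

Step 16
Reactants: 23 iodolactone acid
Product: 24 iodolactone methyl ester
Conditions: Me3SiCHN2, PhMe–MeOH, 0 °C
Reagents that add atoms: (trimethylsilyl)diazomethane, C[Si](C)(C)C=[N+]=[N-]
Why: Neutral methylation of the free carboxylic acid (the future C4); lactone and tertiary iodide are untouched.

Step 17
Reactants: 24 iodolactone methyl ester
Product: 25 half-ester (C3 carboxylic acid trans to H-12, C3 methyl ester cis to H-12, C10=C11 restored)
Conditions: Zn, AcOH, THF, rt
Reagents that add atoms: none
Why: Reductive elimination of the anti-disposed iodide and acyloxy group by zinc regenerates C10=C11 and frees the C15 carboxylic acid, so the two carboxyls are now an acid and a methyl ester of known configuration.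

Step 18
Reactants: 25 half-ester
Product: 27 tricyclic β-keto phosphonate (rings A–C; C15 ketone bonded to C7), via acyl imidazolide 26 (not isolated)
Conditions: 1,1'-carbonyldiimidazole, THF, rt; then LiN(iPr)2 (3.5 equiv), THF (0.01 M), −78 → 0 °C; aq. NH4Cl
Reagents that add atoms: none
Why: Claisen-type acylation of a phosphonate-stabilised carbanion by an acyl imidazolide, intramolecular and 7-exo-trig, helped by the cis alkene and the quaternary C3; the imidazolide is far more electrophilic than the hindered methyl ester, and the β-keto phosphonate is deprotonated as it forms.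

Step 19
Reactants: 27 tricyclic β-keto phosphonate
Product: 28 tricyclic α-methylene ketone (C7=C6H2)
Conditions: aq. CH2O, K2CO3, THF, 0 °C → rt
Reagents that add atoms: formaldehyde, C=O
Why: Horner–Wadsworth–Emmons reaction of a cyclic α-phosphono ketone with formaldehyde, the standard route to α-methylene ketones; it brings in C6, and 28 is used at once.

Step 20
Reactants: 28 tricyclic α-methylene ketone
Product: 30 tetracyclic keto lactam (rings A–D, N5–H), via amino ketone 29 (not isolated)
Conditions: NH3 (7 M in MeOH), rt → 60 °C (sealed)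
Reagents that add atoms: ammonia, N
Why: Conjugate addition of ammonia to the α-methylene ketone, then 6-exo-trig lactamisation of the amine onto the C3 methyl ester; C7 is epimerisable next to the ketone and only the epimer with C6 on the ester face can close, so the bridged bicycle fixes C7.

Step 21
Reactants: 30 tetracyclic keto lactam
Product: 31 tetracyclic C15 nitrile
Conditions: TosMIC, KOtBu, DME–EtOH, 0 → 40 °C
Reagents that add atoms: p-toluenesulfonylmethyl isocyanide, Cc1ccc(cc1)S(=O)(=O)C[N+]#[C-]
Why: van Leusen reductive cyanation; the ketone cannot enolise (C3 quaternary, C7 bridgehead), which suits the basic conditions, and the C15 configuration formed here is lost in the next step.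

Step 22
Reactants: 31 tetracyclic C15 nitrile
Product: 32 tetracyclic C15 allyl nitrile
Conditions: LiN(iPr)2 (2.2 equiv), THF, −78 °C; allyl bromide (1.05 equiv), −78 → −40 °C
Reagents that add atoms: allyl bromide, C=CCBr
Why: Alkylation of a tertiary nitrile-stabilised carbanion, a reliable route to congested quaternary carbons; the planar anion should be allylated on the lactam face because the other face is screened by the C1 CH2OSi(iPr)3 group, which sets C15, and the carbanion is far more nucleophilic than the lithium amidate.

Step 23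
Reactants: 32 tetracyclic C15 allyl nitrile
Product: 34 tetracyclic C15 hydroxymethyl compound, via aldehyde 33 (not isolated)
Conditions: iBu2AlH, CH2Cl2, −78 → −20 °C; aq. potassium sodium tartrate (KNaC4H4O6), wet SiO2; then NaBH4, MeOH, 0 °C
Reagents that add atoms: water, O
Why: Hydride reduction of the nitrile stops at the aluminium imine, which is hydrolysed to aldehyde 33 and reduced by NaBH4; the lactam N–H is first converted into its aluminium amide and so resists reduction.

Step 24
Reactants: 34 tetracyclic C15 hydroxymethyl compound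
Product: 35 tetracyclic C15 acetoxymethyl compound
Conditions: Ac2O, pyridine, DMAP (cat.), CH2Cl2, rt
Reagents that add atoms: acetic anhydride, CC(=O)OC(C)=O
Why: Acylation of a neopentyl primary alcohol under nucleophilic catalysis; the secondary lactam is not acylated under these conditions.

Step 25
Reactants: 35 tetracyclic C15 acetoxymethyl compound
Product: 37 C18 primary alcohol, via alkylborane 36 (not isolated)
Conditions: 9-BBN, THF, rt; then H2O2, pH 7 buffer (NaH2PO4/Na2HPO4)
Reagents that add atoms: hydrogen peroxide, OO
Why: Anti-Markovnikov hydroboration–oxidation of the terminal alkene; buffered oxidation preserves the acetate and the tetrasubstituted alkene does not react.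

Step 26
Reactants: 37 C18 primary alcohol
Product: 38 C18 aldehyde
Conditions: Dess–Martin periodinane, NaHCO3, CH2Cl2, rt
Reagents that add atoms: none
Why: Dess–Martin oxidation of a primary alcohol to the aldehyde under buffered conditions.

Step 27
Reactants: 38 C18 aldehyde; 39 (4S)-4-benzyl-3-propanoyl-1,3-oxazolidin-2-one
Product: 40 syn-aldol adduct (C18 carbinol, C19 methyl, C20 as imide carbonyl)
Conditions: 39, Bu2BOTf, Et3N, CH2Cl2, −78 → 0 °C; 38, −78 → 0 °C; pH 7 buffer (NaH2PO4/Na2HPO4), MeOH, H2O2
Reagents that add atoms: none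
Why: Evans syn-aldol reaction: the (Z)-boron enolate of the (S)-benzyl imide reacts through a closed chair transition state to give the (2S,3R)-syn adduct, which is (18R,19R) in the target; the aldehyde has no nearby stereocentre, so reagent control decides.

Step 28
Reactants: 40 syn-aldol adduct
Product: 41 C18 tert-butyldimethylsilyl ether
Conditions: tBuMe2SiOTf, 2,6-lutidine, CH2Cl2, −78 °C
Reagents that add atoms: tert-butyldimethylsilyl triflate, CC(C)(C)[Si](C)(C)OS(=O)(=O)C(F)(F)F
Why: Silylation of the secondary alcohol so that it cannot compete (oxetane formation) in the ring closure.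

Step 29
Reactants: 41 C18 tert-butyldimethylsilyl ether
Product: 42 C20 primary alcohol
Conditions: NaBH4, THF–H2O, 0 °C → rt
Reagents that add atoms: none
Why: Reductive cleavage of the N-acyloxazolidinone to the primary alcohol with NaBH4 in wet THF, conditions that spare the acetate and the lactam; the auxiliary is recovered.

Step 30
Reactants: 42 C20 primary alcohol
Product: 43 C20 primary iodide
Conditions: I2, PPh3, imidazole, CH2Cl2, 0 °C → rt
Reagents that add atoms: iodine, II
Why: Appel-type iodination of a primary alcohol; a soft, reactive leaving group is chosen to favour N- over O-alkylation.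

Step 31
Reactants: 43 C20 primary iodide
Product: 44 pentacyclic bis-silyl ether (rings A–E)
Conditions: KN(SiMe3)2, THF (0.005 M), −78 → 45 °C
Reagents that add atoms: none
Why: Intramolecular N-alkylation of the lactam anion (9-exo-tet) under high dilution closes ring E; the C16–C20 chain is held on the lactam face of C15 by the rigid tetracycle, which brings N5 and C20 together.

Step 32
Reactants: 44 pentacyclic bis-silyl ether
Product: 45 pentacyclic diol (C1 CH2OH, C18 OH)
Conditions: HF·pyridine, pyridine–THF, 0 °C → rt
Reagents that add atoms: none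
Why: Fluoride-mediated cleavage of both silyl ethers under buffered conditions that leave the acetate in place.

Step 33
Reactants: 45 pentacyclic diol
Product: 46 pentacyclic C1 carboxylic acid
Conditions: TEMPO (cat.), PhI(OAc)2, MeCN–H2O, rt
Reagents that add atoms: water, O
Why: Nitroxyl-catalysed oxidation, selective for the primary alcohol and carried through the aldehyde hydrate to the acid under neutral conditions, so the hindered C18 alcohol and the C1 configuration are kept.

Step 34
Reactants: 46 pentacyclic C1 carboxylic acid
Product: 47 CNP0296366.1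
Conditions: Me3SiCHN2, PhMe–MeOH, 0 °C
Reagents that add atoms: (trimethylsilyl)diazomethane, C[Si](C)(C)C=[N+]=[N-]
Why: Neutral methylation of the acid with (trimethylsilyl)diazomethane, which does not epimerise the concave C1 ester.

## Compound list

1 | 5-iodopent-1-yne | C#CCCCI | starting material
2 | diethyl pent-4-yn-1-ylphosphonate | C#CCCCP(=O)(OCC)OCC | intermediate
3 | diethyl [5-(trimethylstannyl)pent-4-yn-1-yl]phosphonate | C[Sn](C)(C)C#CCCCP(=O)(OCC)OCC | intermediate
4 | dimethyl malonate | COC(=O)CC(=O)OC | starting material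
5 | tert-butyl bromoacetate | CC(C)(C)OC(=O)CBr | starting material
6 | 1-tert-butyl 2,2-dimethyl ethane-1,2,2-tricarboxylate | COC(=O)C(CC(=O)OC(C)(C)C)C(=O)OC | intermediate
7 | [5-(diethoxyphosphoryl)pent-1-yn-1-yl]lead triacetate | CC(=O)O[Pb](OC(C)=O)(OC(C)=O)C#CCCCP(=O)(OCC)OCC | intermediate (not isolated)
8 | 1-tert-butyl 2,2-dimethyl 7-(diethoxyphosphoryl)hept-3-yne-1,2,2-tricarboxylate | COC(=O)C(CC(=O)OC(C)(C)C)(C#CCCCP(=O)(OCC)OCC)C(=O)OC | intermediate
9 | 1-tert-butyl 2,2-dimethyl 7-(diethoxyphosphoryl)-3,4-dimethylideneheptane-1,2,2-tricarboxylate | COC(=O)C(CC(=O)OC(C)(C)C)(C(=C)C(=C)CCCP(=O)(OCC)OCC)C(=O)OC | intermediate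
10 | trimethylsilyl 8-(diethoxyphosphoryl)-3,3-bis(methoxycarbonyl)-4,5-dimethylideneoctanoate | COC(=O)C(CC(=O)O[Si](C)(C)C)(C(=C)C(=C)CCCP(=O)(OCC)OCC)C(=O)OC | intermediate (not isolated)
11 | 8-(diethoxyphosphoryl)-3,3-bis(methoxycarbonyl)-4,5-dimethylideneoctanoic acid | COC(=O)C(CC(=O)O)(C(=C)C(=C)CCCP(=O)(OCC)OCC)C(=O)OC | intermediate
12 | mixed anhydride of 11 with isobutyl hydrogen carbonate | COC(=O)C(CC(=O)OC(=O)OCC(C)C)(C(=C)C(=C)CCCP(=O)(OCC)OCC)C(=O)OC | intermediate (not isolated)
13 | dimethyl 2-(3-diazo-2-oxopropyl)-2-[6-(diethoxyphosphoryl)-3-methylidenehex-1-en-2-yl]propanedioate | [N-]=[N+]=CC(=O)CC(C(=O)OC)(C(=O)OC)C(=C)C(=C)CCCP(=O)(OCC)OCC | intermediate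
14 | dimethyl (1R,5S)-1-[5-(diethoxyphosphoryl)pent-1-en-2-yl]-4-oxobicyclo[3.1.0]hexane-2,2-dicarboxylate | O=C1CC(C(=O)OC)(C(=O)OC)[C@]2(C(=C)CCCP(=O)(OCC)OCC)C[C@H]12 | intermediate
15 | dimethyl (1R,5S)-1-[5-(diethoxyphosphoryl)pent-1-en-2-yl]-4,4-dimethoxybicyclo[3.1.0]hexane-2,2-dicarboxylate | COC1(OC)CC(C(=O)OC)(C(=O)OC)[C@]2(C(=C)CCCP(=O)(OCC)OCC)C[C@H]12 | intermediate
16 | dimethyl (3aS)-6-[3-(diethoxyphosphoryl)propyl]-3,3-dimethoxy-3,3a,4,5-tetrahydropentalene-1,1(2H)-dicarboxylate | COC1(OC)CC(C(=O)OC)(C(=O)OC)C2=C(CCCP(=O)(OCC)OCC)CC[C@H]12 | intermediate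
17 | dimethyl (3aS)-6-[3-(diethoxyphosphoryl)propyl]-3-oxo-3,3a,4,5-tetrahydropentalene-1,1(2H)-dicarboxylate | O=C1CC(C(=O)OC)(C(=O)OC)C2=C(CCCP(=O)(OCC)OCC)CC[C@H]12 | intermediate
18 | dimethyl (3aR)-6-[3-(diethoxyphosphoryl)propyl]-3-methylidene-3,3a,4,5-tetrahydropentalene-1,1(2H)-dicarboxylate | C=C1CC(C(=O)OC)(C(=O)OC)C2=C(CCCP(=O)(OCC)OCC)CC[C@H]12 | intermediate
19 | B-alkyl-9-borabicyclo[3.3.1]nonane from 18 (boron on the new CH2 at C1; H-1 cis to H-12) | B1(C2CCCC1CCC2)C[C@@H]1CC(C(=O)OC)(C(=O)OC)C2=C(CCCP(=O)(OCC)OCC)CC[C@H]12 | intermediate (not isolated)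
20 | dimethyl (3R,3aR)-6-[3-(diethoxyphosphoryl)propyl]-3-(hydroxymethyl)-3,3a,4,5-tetrahydropentalene-1,1(2H)-dicarboxylate | OC[C@@H]1CC(C(=O)OC)(C(=O)OC)C2=C(CCCP(=O)(OCC)OCC)CC[C@H]12 | intermediate
21 | dimethyl (3R,3aR)-6-[3-(diethoxyphosphoryl)propyl]-3-{[tri(propan-2-yl)silyl]oxymethyl}-3,3a,4,5-tetrahydropentalene-1,1(2H)-dicarboxylate | CC(C)[Si](C(C)C)(C(C)C)OC[C@@H]1CC(C(=O)OC)(C(=O)OC)C2=C(CCCP(=O)(OCC)OCC)CC[C@H]12 | intermediate
22 | 1,1-dicarboxylic acid corresponding to 21 | CC(C)[Si](C(C)C)(C(C)C)OC[C@@H]1CC(C(=O)O)(C(=O)O)C2=C(CCCP(=O)(OCC)OCC)CC[C@H]12 | intermediate (not isolated)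
23 | iodolactone acid: γ-lactone from the C3 carboxyl trans to H-12 onto C10, iodine on C11 cis to H-12, free C3 carboxyl, C1 CH2OSi(iPr)3 | CC(C)[Si](C(C)C)(C(C)C)OC[C@@H]1C[C@]2(C(=O)O)C(=O)O[C@]3(CCCP(=O)(OCC)OCC)CC[C@H]1[C@]23I | intermediate
24 | methyl ester of 23 | CC(C)[Si](C(C)C)(C(C)C)OC[C@@H]1C[C@]2(C(=O)OC)C(=O)O[C@]3(CCCP(=O)(OCC)OCC)CC[C@H]1[C@]23I | intermediate
25 | half-ester: C3 carboxylic acid trans to H-12 (future C15), C3 methyl ester cis to H-12 (C4), C10=C11 restored | CC(C)[Si](C(C)C)(C(C)C)OC[C@@H]1C[C@@](C(=O)O)(C(=O)OC)C2=C(CCCP(=O)(OCC)OCC)CC[C@H]12 | intermediate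
26 | acyl imidazolide of 25 | CC(C)[Si](C(C)C)(C(C)C)OC[C@@H]1C[C@@](C(=O)n2ccnc2)(C(=O)OC)C2=C(CCCP(=O)(OCC)OCC)CC[C@H]12 | intermediate (not isolated)
27 | tricyclic β-keto phosphonate (rings A–C): C15 ketone bonded to C7, P(O)(OEt)2 on C7 (both C7 epimers), C3 CO2Me, C1 CH2OSi(iPr)3 | CC(C)[Si](C(C)C)(C(C)C)OC[C@@H]1C[C@]2(C(=O)OC)C(=O)C(P(=O)(OCC)OCC)CCC3=C2[C@@H]1CC3 | intermediate
28 | tricyclic α-methylene ketone (C7=C6H2) | CC(C)[Si](C(C)C)(C(C)C)OC[C@@H]1C[C@]2(C(=O)OC)C(=O)C(=C)CCC3=C2[C@@H]1CC3 | intermediate
29 | tricyclic β-amino ketone (C6–NH2, both C7 epimers) | CC(C)[Si](C(C)C)(C(C)C)OC[C@@H]1C[C@]2(C(=O)OC)C(=O)C(CN)CCC3=C2[C@@H]1CC3 | intermediate (not isolated)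
30 | tetracyclic keto lactam (rings A–D), N5–H, C15 ketone | CC(C)[Si](C(C)C)(C(C)C)OC[C@@H]1C[C@@]23C(=O)NC[C@@H](CCC4=C2[C@@H]1CC4)C3=O | intermediate
31 | tetracyclic C15 nitrile (both C15 epimers) | CC(C)[Si](C(C)C)(C(C)C)OC[C@@H]1C[C@@]23C(=O)NC[C@@H](CCC4=C2[C@@H]1CC4)C3C#N | intermediate
32 | tetracyclic C15 allyl nitrile (allyl on the lactam face) | CC(C)[Si](C(C)C)(C(C)C)OC[C@@H]1C[C@@]23C(=O)NC[C@@H](CCC4=C2[C@@H]1CC4)[C@]3(C#N)CC=C | intermediate
33 | tetracyclic C15 allyl aldehyde | CC(C)[Si](C(C)C)(C(C)C)OC[C@@H]1C[C@@]23C(=O)NC[C@@H](CCC4=C2[C@@H]1CC4)[C@]3(C=O)CC=C | intermediate (not isolated)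
34 | tetracyclic C15 allyl hydroxymethyl compound | CC(C)[Si](C(C)C)(C(C)C)OC[C@@H]1C[C@@]23C(=O)NC[C@@H](CCC4=C2[C@@H]1CC4)[C@]3(CO)CC=C | intermediate
35 | tetracyclic C15 allyl acetoxymethyl compound | CC(C)[Si](C(C)C)(C(C)C)OC[C@@H]1C[C@@]23C(=O)NC[C@@H](CCC4=C2[C@@H]1CC4)[C@]3(COC(C)=O)CC=C | intermediate
36 | B-alkyl-9-borabicyclo[3.3.1]nonane from 35 (boron on C18) | CC(C)[Si](C(C)C)(C(C)C)OC[C@@H]1C[C@@]23C(=O)NC[C@@H](CCC4=C2[C@@H]1CC4)[C@]3(COC(C)=O)CCCB1C2CCCC1CCC2 | intermediate (not isolated)
37 | C18 primary alcohol (3-hydroxypropyl on C15) | CC(C)[Si](C(C)C)(C(C)C)OC[C@@H]1C[C@@]23C(=O)NC[C@@H](CCC4=C2[C@@H]1CC4)[C@]3(COC(C)=O)CCCO | intermediate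
38 | C18 aldehyde (3-oxopropyl on C15) | CC(C)[Si](C(C)C)(C(C)C)OC[C@@H]1C[C@@]23C(=O)NC[C@@H](CCC4=C2[C@@H]1CC4)[C@]3(COC(C)=O)CCC=O | intermediate
39 | (4S)-4-benzyl-3-propanoyl-1,3-oxazolidin-2-one | CCC(=O)N1[C@@H](Cc2ccccc2)COC1=O | starting material
40 | syn-aldol adduct: (18R)-hydroxy, (19R in target sense)-methyl, C20 as N-acyl oxazolidinone | CC(C)[Si](C(C)C)(C(C)C)OC[C@@H]1C[C@@]23C(=O)NC[C@@H](CCC4=C2[C@@H]1CC4)[C@]3(COC(C)=O)CC[C@@H](O)[C@H](C)C(=O)N1[C@@H](Cc2ccccc2)COC1=O | intermediate
41 | C18 tert-butyldimethylsilyl ether of 40 | CC(C)[Si](C(C)C)(C(C)C)OC[C@@H]1C[C@@]23C(=O)NC[C@@H](CCC4=C2[C@@H]1CC4)[C@]3(COC(C)=O)CC[C@@H](O[Si](C)(C)C(C)(C)C)[C@H](C)C(=O)N1[C@@H](Cc2ccccc2)COC1=O | intermediate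
42 | C20 primary alcohol | CC(C)[Si](C(C)C)(C(C)C)OC[C@@H]1C[C@@]23C(=O)NC[C@@H](CCC4=C2[C@@H]1CC4)[C@]3(COC(C)=O)CC[C@@H](O[Si](C)(C)C(C)(C)C)[C@H](C)CO | intermediate
43 | C20 primary iodide | CC(C)[Si](C(C)C)(C(C)C)OC[C@@H]1C[C@@]23C(=O)NC[C@@H](CCC4=C2[C@@H]1CC4)[C@]3(COC(C)=O)CC[C@@H](O[Si](C)(C)C(C)(C)C)[C@H](C)CI | intermediate
44 | pentacycle (rings A–E) with C1 CH2OSi(iPr)3 and C18 OSiMe2tBu | CC(C)[Si](C(C)C)(C(C)C)OC[C@@H]1C[C@@]23C(=O)N4C[C@@H](CCC5=C2[C@@H]1CC5)[C@]3(COC(C)=O)CC[C@@H](O[Si](C)(C)C(C)(C)C)[C@H](C)C4 | intermediate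
45 | pentacyclic diol (C1 CH2OH, C18 OH) | OC[C@@H]1C[C@@]23C(=O)N4C[C@@H](CCC5=C2[C@@H]1CC5)[C@]3(COC(C)=O)CC[C@@H](O)[C@H](C)C4 | intermediate
46 | pentacyclic C1 carboxylic acid | OC(=O)[C@@H]1C[C@@]23C(=O)N4C[C@@H](CCC5=C2[C@@H]1CC5)[C@]3(COC(C)=O)CC[C@@H](O)[C@H](C)C4 | intermediate
47 | CNP0296366.1, (1R,3R,7S,12R,15R,18R,19R) in the labels used here | COC(=O)[C@@H]1C[C@@]23C(=O)N4C[C@@H](CCC5=C2[C@@H]1CC5)[C@]3(COC(C)=O)CC[C@@H](O)[C@H](C)C4 | target

## Step count and least certain steps

Total: 34 steps. Longest linear sequence: 33 steps (steps 1, 2 and 4–34, from 1); step 3 is a one-step branch and 39 is purchased.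

**Step 10 (key step).** The most likely failure is diversion of the nickelacycle: β-hydride elimination from C13 to a ring-opened diene, or unproductive insertion into the ring-fusion bond, because the alkene is flanked by a quaternary cyclopropane carbon and the phosphonate can hold the metal. The fallback is the thermal diradical shift, made safe against loss of configuration by a covalent chiral auxiliary. It sets out from 14, which is ketalised with (2R,3R)-2,3-bis(trimethylsilyloxy)butane and catalytic Me3SiOTf to the dioxolane F1. Flash vacuum thermolysis (about 550 °C, base-washed quartz), the precedented 1,3-shift of this skeleton, then gives the rearranged ketal F2. Any ring-flip through the C11–C12 diradical now shows up as the C12 epimer F3, a diastereomer that is removed by chromatography; this would also correct a modest enantiomeric excess from step 8. Mild acid hydrolysis of F2 comes back to the route at 17.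

**Step 5.** The ruthenium methylidene may add too slowly to an alkyne flanked by a quaternary carbon, and the catalyst may decay under ethylene first. The fallback changes the alkyne into carbonyls: from 8, catalytic RuO2 with NaIO4 gives the 1,2-diketone F4, and double methylenation with Cp2TiMe2 in toluene at 70 °C (neutral, so the tert-butyl ester survives) comes back at 9.

**Step 15.** Closure may run in the kinetic four-membered mode at C11, which by the same cis-fusion rule would engage the other carboxyl and invert C3, or the hindered tetrasubstituted alkene may form its iodonium ion too slowly. The fallback drops the tether: from 21, one equivalent of KOH in aqueous methanol gives both half-esters, 25 and the epimeric half-ester F5, which are separated. F5 is re-methylated with Me3SiCHN2 and recycled to 21, and the route continues from 25.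

**Step 22.** Facial selectivity may be poor, or nitrogen may be allylated, because the lithium amidate sits on the face that has to be attacked. The fallback delivers the allyl group by a neutral [3,3] shift: from 31, iBu2AlH gives the aldehyde F6; KH and allyl bromide give the allyl enol ether F7 (any C-allylated product is already 33); heating in toluene (140–180 °C) effects the Claisen rearrangement and comes back at 33, which is reduced as in step 23.

**Step 31.** Oligomerisation, E2 elimination of the β-branched iodide or O-alkylation may outrun the nine-membered ring closure. The fallback closes the same bond through an N-acyliminium ion: from 42, Dess–Martin oxidation gives the aldehyde F8, and Et3SiH with CF3CO2H in CH2Cl2 at 0 °C reduces the cyclic N-acyl hemiaminal, coming back at 44. C19 would have to be checked for epimerisation through the enamide.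

## Further compounds

F1 | step 10 | (4R,5R)-4,5-dimethyl-1,3-dioxolane ketal of 14 | C[C@H]1OC2(O[C@@H]1C)CC(C(=O)OC)(C(=O)OC)[C@]3(C(=C)CCCP(=O)(OCC)OCC)C[C@H]23
F2 | step 10 | (4R,5R)-4,5-dimethyl-1,3-dioxolane ketal of 17 | C[C@H]1OC2(O[C@@H]1C)CC(C(=O)OC)(C(=O)OC)C3=C(CCCP(=O)(OCC)OCC)CC[C@H]23
F3 | step 10 | C12 epimer of F2 | C[C@H]1OC2(O[C@@H]1C)CC(C(=O)OC)(C(=O)OC)C3=C(CCCP(=O)(OCC)OCC)CC[C@@H]23
F4 | step 5 | 1-tert-butyl 2,2-dimethyl 7-(diethoxyphosphoryl)-3,4-dioxoheptane-1,2,2-tricarboxylate | COC(=O)C(CC(=O)OC(C)(C)C)(C(=O)C(=O)CCCP(=O)(OCC)OCC)C(=O)OC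
F5 | step 15 | C3 epimer of 25 (acid cis to H-12, methyl ester trans) | CC(C)[Si](C(C)C)(C(C)C)OC[C@@H]1C[C@](C(=O)O)(C(=O)OC)C2=C(CCCP(=O)(OCC)OCC)CC[C@H]12
F6 | step 22 | tetracyclic C15 aldehyde from 31 (both C15 epimers) | CC(C)[Si](C(C)C)(C(C)C)OC[C@@H]1C[C@@]23C(=O)NC[C@@H](CCC4=C2[C@@H]1CC4)C3C=O
F7 | step 22 | allyl enol ether of F6 (either alkene isomer) | CC(C)[Si](C(C)C)(C(C)C)OC[C@@H]1C[C@@]23C(=O)NC[C@@H](CCC4=C2[C@@H]1CC4)C3=COCC=C
F8 | step 31 | C20 aldehyde from 42 | CC(C)[Si](C(C)C)(C(C)C)OC[C@@H]1C[C@@]23C(=O)NC[C@@H](CCC4=C2[C@@H]1CC4)[C@]3(COC(C)=O)CC[C@@H](O[Si](C)(C)C(C)(C)C)[C@H](C)C=O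
A1 | alternative 1 | pentacyclic (16Z)-allylic alcohol, the target with an extra C16=C17 alkene | COC(=O)[C@@H]1C[C@@]23C(=O)N4C[C@@H](CCC5=C2[C@@H]1CC5)[C@]3(COC(C)=O)/C=C\[C@@H](O)[C@H](C)C4
A2 | alternative 1 | tetracyclic seco aldehyde: (Z)-2-iodovinyl on C15, (2R)-2-methyl-3-oxopropyl on N5 | COC(=O)[C@@H]1C[C@@]23C(=O)N(C[C@@H](C)C=O)C[C@@H](CCC4=C2[C@@H]1CC4)[C@]3(COC(C)=O)/C=C\I
A3 | alternative 2 | cyclopentene-fused cycloheptene acid with the vicinal quaternary carbons C3 and C15 | COC(=O)CC[C@@]1(C(=O)O)C2=C(CCC2)CC[C@H](CO[Si](C)(C)C(C)(C)C)[C@]1(COCc3ccc(OC)cc3)C=C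
A4 | alternative 2 | eleven-membered allylic lactone (C3 unassigned, lost on enolisation; ring alkene drawn cis within the ring, geometry to be fixed by the transition state) | COC(=O)CCC1C(=O)OC/C=C(/COCc2ccc(OC)cc2)[C@@H](CO[Si](C)(C)C(C)(C)C)CCC2=C1CCC2
A5 | alternative 3 | bridged lactam–azonane with a vinyl group on C7 and an enol triflate on C10 | COC(=O)[C@@H]1C[C@]2(C3=C(OS(=O)(=O)C(F)(F)F)CC[C@H]13)C(=O)N4C[C@@H](C=C)[C@]2(COC(C)=O)CC[C@@H](O[Si](C)(C)C(C)(C)C)[C@H](C)C4
A6 | alternative 3 | N-carboxymethyl nine-membered lactam with an (E)-3-(trimethylsilyl)prop-1-enyl group on C15 | COC(=O)[C@@H]1C[C@]2(C3=C(OS(=O)(=O)C(F)(F)F)CC[C@H]13)C(=O)N(CC(=O)O)C[C@@H](C)[C@H](O[Si](C)(C)C(C)(C)C)CC[C@@]2(COC(C)=O)/C=C/C[Si](C)(C)C
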